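**Retrosynthetic overview**
1. Target 35 ⇐ acetylation of the C11 tertiary alcohol; ε-lactone ⇐ lactonisation of the C16 acid onto the C3 tertiary alcohol; C15 ⇐ asymmetric hydrogenation of an α-substituted acrylic acid; C11 carbinol ⇐ MeMgBr addition to a C11 ketone.
2. Cyclohexanone and oxolane rings together (bonds C1–C10 and C13–C14) ⇐ intramolecular Diels–Alder reaction of a 2-silyloxydiene (arm on C9) with an enamide (arm on C2) across a preformed oxonene.
3. Oxonene ⇐ ring-closing metathesis (C6=C7); C3 ⇐ chelation-controlled butenyl Grignard addition to a C3 methyl ketone.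
4. Key C2–C3 bond and the C2 stereocentre ⇐ intermolecular Evans syn-aldol of glycolyl imide 8 with acetaldehyde 9; C9 ⇐ Brown methallylation of aldehyde 2.
5. Ring order: nine-membered oxonene, then cyclohexane and oxolane in one step, then the seven-membered lactone.

Assumption: names use the eunicellane locants of the target (C2/C9 ether carbons, C1/C10 ring fusion, C3 lactone carbinol, C6=C7, C11 acetoxy carbon, C14–C15–C16 lactone arm); TBS = tert-butyldimethylsilyl, PMB = 4-methoxybenzyl; compound 1 is taken as commercial.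

**Route**

Step 1
Reactants: 1 3-[(4-methoxybenzyl)oxy]propan-1-ol
Product: 2 3-[(4-methoxybenzyl)oxy]propanal
Conditions: Dess–Martin periodinane, pyridine, CH2Cl2, 0 °C → rt
Reagents that add atoms: none
Why: Dess–Martin oxidation takes the primary alcohol to the aldehyde without over-oxidation and leaves the PMB ether intact.

Step 2
Reactants: 2 3-[(4-methoxybenzyl)oxy]propanal
Product: 3 (S)-1-[(4-methoxybenzyl)oxy]-5-methylhex-5-en-3-ol
Conditions: (−)-Ipc2BOMe, 2-methylallylmagnesium chloride, Et2O, −78 °C → rt; then 2, −78 °C; NaOH, H2O2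
Reagents that add atoms: 2-methylallylmagnesium chloride, C=C(C)C[Mg]Cl
Why: Brown asymmetric carbonyl methallylation: the (+)-α-pinene-derived B-methallyldiisopinocampheylborane adds through a chair six-membered transition state to the Si face of the aldehyde, setting C9 as S.

Step 3
Reactants: 3 (S)-1-[(4-methoxybenzyl)oxy]-5-methylhex-5-en-3-ol; 4 bromoacetic acid
Product: 5 2-{[(S)-1-(4-methoxybenzyloxy)-5-methylhex-5-en-3-yl]oxy}acetic acid
Conditions: NaH, THF, 0 °C → rt; then aq. HCl
Reagents that add atoms: none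
Why: Williamson ether synthesis: the sodium alkoxide of 3 displaces bromide from sodium bromoacetate by SN2 at a primary carbon, so C9 is untouched.

Step 4
Reactants: 5 glycolic acid ether; 6 (R)-4-benzyloxazolidin-2-one
Product: 8 (R)-4-benzyl-3-(2-{[(S)-1-(4-methoxybenzyloxy)-5-methylhex-5-en-3-yl]oxy}acetyl)oxazolidin-2-one, via mixed pivalic anhydride 7 (not isolated)
Conditions: PivCl, Et3N, THF, −78 → 0 °C; then 6, n-BuLi, THF, −78 → 0 °C
Reagents that add atoms: none
Why: N-acylation of the lithiated oxazolidinone by the mixed anhydride occurs at the unhindered glycolyl carbonyl and touches no stereocentre.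

Step 5
Reactants: 8 N-glycolyl imide; 9 acetaldehyde
Product: 11 (R)-4-benzyl-3-[(2R,3S)-3-hydroxy-2-{[(S)-1-(4-methoxybenzyloxy)-5-methylhex-5-en-3-yl]oxy}butanoyl]oxazolidin-2-one, via (Z)-boron enolate 10 (not isolated)
Conditions: Bu2BOTf, Et3N, CH2Cl2, −78 → 0 °C; 9, −78 → 0 °C; H2O2, pH 7 buffer, MeOH
Reagents that add atoms: none
Why: Evans syn-aldol: the (Z)-boron enolate reacts through a Zimmerman–Traxler chair on the face away from the auxiliary benzyl group, forming the C2–C3 bond and setting C2 (the target configuration) with a syn C3 hydroxyl that is oxidised later.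

Step 6
Reactants: 11 syn-aldol adduct
Product: 12 (2S,3S)-2-{[(S)-1-(4-methoxybenzyloxy)-5-methylhex-5-en-3-yl]oxy}butane-1,3-diol
Conditions: LiBH4, MeOH (1 equiv), THF, 0 °C
Reagents that add atoms: none
Why: Reductive removal of the auxiliary: LiBH4 reduces the exocyclic imide carbonyl to the C1 primary alcohol and releases the oxazolidinone without epimerising C2.

Step 7
Reactants: 12 1,3-diol
Product: 13 (2S,3S)-4-(TBS-oxy)-3-{[(S)-1-(4-methoxybenzyloxy)-5-methylhex-5-en-3-yl]oxy}butan-2-ol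
Conditions: TBSCl, imidazole, CH2Cl2, 0 °C
Reagents that add atoms: tert-butyldimethylsilyl chloride, CC(C)(C)[Si](C)(C)Cl
Why: Silylation is selective for the primary C1 hydroxyl over the hindered secondary one.

Step 8
Reactants: 13 mono-TBS ether
Product: 14 (S)-4-(TBS-oxy)-3-{[(S)-1-(4-methoxybenzyloxy)-5-methylhex-5-en-3-yl]oxy}butan-2-one
Conditions: Dess–Martin periodinane, pyridine, CH2Cl2, 0 °C → rt
Reagents that add atoms: none
Why: Dess–Martin oxidation gives the C3 methyl ketone under non-basic conditions, so the α-alkoxy stereocentre C2 is kept.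

Step 9
Reactants: 14 methyl ketone
Product: 15 (2S,3S)-1-(TBS-oxy)-3-methyl-2-{[(S)-1-(4-methoxybenzyloxy)-5-methylhex-5-en-3-yl]oxy}hept-6-en-3-ol
Conditions: but-3-enylmagnesium bromide, Et2O, −78 °C
Reagents that add atoms: but-3-enylmagnesium bromide, C=CCC[Mg]Br
Why: Cram-chelate Grignard addition: magnesium bridges the ketone oxygen and the α-ether oxygen and the nucleophile enters from the face of H-2 (away from CH2OTBS), setting C3 as S.

Step 10
Reactants: 15 tertiary alcohol
Product: 16 bis-TBS ether of 15 (C1 and C3 oxygens silylated)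
Conditions: TBSOTf, 2,6-lutidine, CH2Cl2, 0 °C → rt
Reagents that add atoms: tert-butyldimethylsilyl triflate, CC(C)(C)[Si](C)(C)OS(=O)(=O)C(F)(F)F
Why: The silyl triflate silylates even the tertiary C3 alcohol, protecting it through the oxidations, Grignard additions and enolisation that follow.

Step 11
Reactants: 16 acyclic diene
Product: 17 (2S,3S,9S,6Z)-3-(TBS-oxy)-2-[(TBS-oxy)methyl]-9-[2-(4-methoxybenzyloxy)ethyl]-3,7-dimethyl-2,3,4,5,8,9-hexahydrooxonine
Conditions: RuCl2(=CHPh)(PCy3)(H2IMes) (second-generation Grubbs catalyst, 10 mol %), CH2Cl2 (2 mM), 40 °C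
Reagents that add atoms: none
Why: Ring-closing metathesis of the vinyl and 1,1-disubstituted alkenes closes the nine-membered ether, helped by the gauche preference of the two α-branched ether carbons, and the ring allows only the Z trisubstituted alkene.

Step 12
Reactants: 17 bis-silylated oxonene
Product: 18 oxonene with free C1 hydroxymethyl group (C3–OTBS and PMB ether kept)
Conditions: CSA (0.2 equiv), MeOH/CH2Cl2, 0 °C
Reagents that add atoms: none
Why: Acid-catalysed methanolysis removes the primary TBS ether much faster than the tertiary one and does not cleave the PMB ether.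

Step 13
Reactants: 18 primary alcohol
Product: 19 oxonene-2-carbaldehyde (C1 = CHO)
Conditions: Dess–Martin periodinane, pyridine, CH2Cl2, 0 °C → rt
Reagents that add atoms: none
Why: Dess–Martin oxidation gives the α-alkoxy aldehyde without epimerising C2; it is used crude.

Step 14
Reactants: 19 aldehyde
Product: 20 (E)-N-methoxy-N-methyl-3-(oxonin-2-yl)acrylamide (C1=C14–C15 enamide on C2)
Conditions: Ph3P=CHC(O)N(OMe)Me, CH2Cl2, 40 °C
Reagents that add atoms: N-methoxy-N-methyl-2-(triphenylphosphoranylidene)acetamide, CON(C)C(=O)C=P(c1ccccc1)(c1ccccc1)c1ccccc1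
Why: Wittig olefination with a stabilised ylide gives the E-enamide, a dienophile that has no enolisable position.

Step 15
Reactants: 20 PMB ether
Product: 21 oxonene with free 2-hydroxyethyl arm on C9 (C11–OH)
Conditions: DDQ, CH2Cl2/pH 7 buffer, 0 °C
Reagents that add atoms: none
Why: Oxidative PMB cleavage by DDQ leaves the alkenes, the enamide and the silyl ether untouched.

Step 16
Reactants: 21 primary alcohol
Product: 22 C11 aldehyde
Conditions: Dess–Martin periodinane, pyridine, CH2Cl2, 0 °C → rt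
Reagents that add atoms: none
Why: Dess–Martin oxidation gives the β-alkoxy aldehyde under neutral conditions, avoiding β-elimination.

Step 17
Reactants: 22 aldehyde
Product: 23 allylic alcohol (C11 carbinol bearing the C12=C13 vinyl group; both C11 epimers)
Conditions: vinylmagnesium bromide (1.2 equiv), THF, −78 °C
Reagents that add atoms: vinylmagnesium bromide, C=C[Mg]Br
Why: Grignard 1,2-addition to the aldehyde is much faster at −78 °C than attack on the Weinreb enamide, and the new carbinol centre is removed in the next step.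

Step 18
Reactants: 23 allylic alcohol
Product: 24 vinyl ketone (C11 ketone)
Conditions: Dess–Martin periodinane, pyridine, CH2Cl2, 0 °C
Reagents that add atoms: none
Why: Dess–Martin oxidation gives the sensitive vinyl ketone under neutral conditions; it is used at once.

Step 19
Reactants: 24 vinyl ketone
Product: 27 tricyclic C11 ketone carrying the C15 Weinreb amide on C14, via silyloxydiene 25 (not isolated), via silyl enol ether cycloadduct 26 (not isolated)
Conditions: TBSOTf, Et3N, CH2Cl2, −78 → 0 °C; PhMe, 60 °C; then 1 M HCl, THF, 0 °C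
Reagents that add atoms: none
Why: Soft enolisation gives the (Z)-2-silyloxydiene, which undergoes an intramolecular Diels–Alder reaction with the (E)-enamide across the cis-2,9-disubstituted oxonene through the amide-exo transition state with the new ring on the oxolane face away from the oxonene carbons, setting C1 and C10 (cis-fused, H-1/H-10 anti to H-2/H-9) and C14 (trans to C2); acid then hydrolyses the silyl enol ether.

Step 20
Reactants: 27 keto Weinreb amide
Product: 28 C11 tertiary alcohol (11R) with C15 methyl ketone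
Conditions: MeMgBr (6 equiv), THF, −78 → 0 °C
Reagents that add atoms: methylmagnesium bromide, C[Mg]Br
Why: Grignard addition: methyl attacks the C11 ketone axially on the convex face (that of H-10 and H-1, anti to the axial C10–C9 bond), leaving the carbinol oxygen equatorial and cis to C9, while the Weinreb amide gives the methyl ketone through its chelated tetrahedral intermediate.

Step 21
Reactants: 28 methyl ketone
Product: 29 enol triflate (C15(OTf)=CH2)
Conditions: KN(SiMe3)2 (2.2 equiv), THF, −78 °C; PhNTf2, −78 → 0 °C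
Reagents that add atoms: N-phenylbis(trifluoromethanesulfonimide), O=S(=O)(N(c1ccccc1)S(=O)(=O)C(F)(F)F)C(F)(F)F
Why: Kinetic deprotonation takes the methyl hydrogen, not the hindered C14–H, and the enolate oxygen is triflated far faster than the hindered tertiary C11 alkoxide.

Step 22
Reactants: 29 enol triflate
Product: 30 α-substituted acrylic acid (C14–C15(=CH2)–C16OOH)
Conditions: Pd(OAc)2 (5 mol %), PPh3, KOAc, CO (1 atm), DMF/H2O, 40 °C
Reagents that add atoms: carbon monoxide, [C-]#[O+]; water, O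
Why: Palladium-catalysed hydroxycarbonylation (oxidative addition, CO insertion, acyl capture by acetate and hydrolysis) installs C16 as the carboxylic acid without touching other groups.

Step 23
Reactants: 30 acrylic acid
Product: 31 (15R)-2-substituted propanoic acid (C3–OTBS, C11–OH)
Conditions: H2 (100 atm), Ru(OAc)2[(R)-BINAP] (2 mol %), MeOH, rt
Reagents that add atoms: none
Why: Carboxylate-directed asymmetric hydrogenation: the (R)-BINAP ruthenium dicarboxylate reduces only the acrylic acid (the isolated trisubstituted alkene is inert) and sets C15 as R under catalyst control.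

Step 24
Reactants: 31 silyl-protected acid
Product: 32 seco-acid (free C3 and C11 tertiary alcohols)
Conditions: HF·pyridine, pyridine, THF, rt → 40 °C
Reagents that add atoms: none
Why: Fluoride-driven desilylation frees the C3 alcohol, and the pyridine buffer prevents protonation of the C6=C7 alkene and transannular etherification.

Step 25
Reactants: 32 seco-acid
Product: 34 11-hydroxy lactone (deacetyl target), via mixed Yamaguchi anhydride 33 (not isolated)
Conditions: 2,4,6-Cl3C6H2COCl, Et3N, THF, rt; then DMAP, PhMe (1 mM), 80 °C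
Reagents that add atoms: none
Why: Yamaguchi lactonisation: the activated acid is attacked by the C3 hydroxyl, which the trans-diequatorial C1/C14 substituents hold next to C16, closing the seven-membered lactone, while the C11 hydroxyl (trans-1,4 across the cyclohexane) cannot reach.

Step 26
Reactants: 34 hydroxy lactone
Product: 35 target CNP0332402.2
Conditions: Ac2O, DMAP, Et3N, CH2Cl2, 40 °C
Reagents that add atoms: acetic anhydride, CC(=O)OC(C)=O
Why: DMAP-catalysed acylation of the remaining tertiary C11 alcohol breaks no C–O bond (configuration retained) and is too weakly basic to epimerise C15.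

**Compound list**
1 | 3-[(4-methoxybenzyl)oxy]propan-1-ol | COc1ccc(COCCCO)cc1 | starting material
2 | 3-[(4-methoxybenzyl)oxy]propanal | COc1ccc(COCCC=O)cc1 | intermediate
3 | (S)-1-[(4-methoxybenzyl)oxy]-5-methylhex-5-en-3-ol | COc1ccc(COCC[C@@H](O)CC(C)=C)cc1 | intermediate
4 | bromoacetic acid | OC(=O)CBr | starting material
5 | 2-{[(S)-1-(4-methoxybenzyloxy)-5-methylhex-5-en-3-yl]oxy}acetic acid | COc1ccc(COCC[C@@H](OCC(=O)O)CC(C)=C)cc1 | intermediate
6 | (R)-4-benzyloxazolidin-2-one | O=C1N[C@H](Cc2ccccc2)CO1 | starting material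
7 | mixed pivalic anhydride of acid 5 | COc1ccc(COCC[C@@H](OCC(=O)OC(=O)C(C)(C)C)CC(C)=C)cc1 | intermediate
8 | (R)-4-benzyl-3-(2-{[(S)-1-(4-methoxybenzyloxy)-5-methylhex-5-en-3-yl]oxy}acetyl)oxazolidin-2-one | COc1ccc(COCC[C@@H](OCC(=O)N2[C@H](Cc3ccccc3)COC2=O)CC(C)=C)cc1 | intermediate
9 | acetaldehyde | CC=O | starting material
10 | (Z)-dibutylboron enolate of imide 8 | CCCCB(CCCC)O/C(N1[C@H](Cc2ccccc2)COC1=O)=C\O[C@H](CCOCc1ccc(OC)cc1)CC(C)=C | intermediate
11 | (R)-4-benzyl-3-[(2R,3S)-3-hydroxy-2-{[(S)-1-(4-methoxybenzyloxy)-5-methylhex-5-en-3-yl]oxy}butanoyl]oxazolidin-2-one | COc1ccc(COCC[C@@H](O[C@H]([C@H](C)O)C(=O)N2[C@H](Cc3ccccc3)COC2=O)CC(C)=C)cc1 | intermediate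
12 | (2S,3S)-2-{[(S)-1-(4-methoxybenzyloxy)-5-methylhex-5-en-3-yl]oxy}butane-1,3-diol | COc1ccc(COCC[C@@H](O[C@H]([C@H](C)O)CO)CC(C)=C)cc1 | intermediate
13 | (2S,3S)-4-(TBS-oxy)-3-{[(S)-1-(4-methoxybenzyloxy)-5-methylhex-5-en-3-yl]oxy}butan-2-ol | COc1ccc(COCC[C@@H](O[C@H]([C@H](C)O)CO[Si](C)(C)C(C)(C)C)CC(C)=C)cc1 | intermediate
14 | (S)-4-(TBS-oxy)-3-{[(S)-1-(4-methoxybenzyloxy)-5-methylhex-5-en-3-yl]oxy}butan-2-one | COc1ccc(COCC[C@@H](O[C@H](C(C)=O)CO[Si](C)(C)C(C)(C)C)CC(C)=C)cc1 | intermediate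
15 | (2S,3S)-1-(TBS-oxy)-3-methyl-2-{[(S)-1-(4-methoxybenzyloxy)-5-methylhex-5-en-3-yl]oxy}hept-6-en-3-ol | COc1ccc(COCC[C@@H](O[C@H]([C@@](C)(O)CCC=C)CO[Si](C)(C)C(C)(C)C)CC(C)=C)cc1 | intermediate
16 | bis-TBS ether of 15 (C1–O and C3–O silylated) | COc1ccc(COCC[C@@H](O[C@H]([C@@](C)(O[Si](C)(C)C(C)(C)C)CCC=C)CO[Si](C)(C)C(C)(C)C)CC(C)=C)cc1 | intermediate
17 | (2S,3S,9S,6Z)-3-(TBS-oxy)-2-[(TBS-oxy)methyl]-9-[2-(4-methoxybenzyloxy)ethyl]-3,7-dimethyl-2,3,4,5,8,9-hexahydrooxonine | COc1ccc(COCC[C@@H]2C/C(C)=C\CC[C@](C)(O[Si](C)(C)C(C)(C)C)[C@H](CO[Si](C)(C)C(C)(C)C)O2)cc1 | intermediate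
18 | oxonene 17 with free C1 hydroxymethyl group | COc1ccc(COCC[C@@H]2C/C(C)=C\CC[C@](C)(O[Si](C)(C)C(C)(C)C)[C@H](CO)O2)cc1 | intermediate
19 | oxonene-2-carbaldehyde (C1 = CHO; stereocentres as in 18) | COc1ccc(COCC[C@@H]2C/C(C)=C\CC[C@](C)(O[Si](C)(C)C(C)(C)C)[C@H](C=O)O2)cc1 | intermediate
20 | (E)-Weinreb enamide on C2 of the oxonene (PMB ether kept) | COc1ccc(COCC[C@@H]2C/C(C)=C\CC[C@](C)(O[Si](C)(C)C(C)(C)C)[C@H](/C=C/C(=O)N(C)OC)O2)cc1 | intermediate
21 | enamide oxonene with 2-hydroxyethyl arm on C9 | OCC[C@@H]1C/C(C)=C\CC[C@](C)(O[Si](C)(C)C(C)(C)C)[C@H](/C=C/C(=O)N(C)OC)O1 | intermediate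
22 | enamide oxonene with C11 aldehyde | O=CC[C@@H]1C/C(C)=C\CC[C@](C)(O[Si](C)(C)C(C)(C)C)[C@H](/C=C/C(=O)N(C)OC)O1 | intermediate
23 | enamide oxonene with C11 allylic alcohol (both C11 epimers) | C=CC(O)C[C@@H]1C/C(C)=C\CC[C@](C)(O[Si](C)(C)C(C)(C)C)[C@H](/C=C/C(=O)N(C)OC)O1 | intermediate
24 | enamide oxonene with C11 vinyl ketone | C=CC(=O)C[C@@H]1C/C(C)=C\CC[C@](C)(O[Si](C)(C)C(C)(C)C)[C@H](/C=C/C(=O)N(C)OC)O1 | intermediate
25 | (Z)-2-(TBS-oxy)-1,3-diene on C9 with (E)-enamide on C2 | C=C/C(O[Si](C)(C)C(C)(C)C)=C/[C@@H]1C/C(C)=C\CC[C@](C)(O[Si](C)(C)C(C)(C)C)[C@H](/C=C/C(=O)N(C)OC)O1 | intermediate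
26 | tricyclic cycloadduct: C11 TBS enol ether; C14 Weinreb amide | CC(C)(C)[Si](C)(C)OC1=CC[C@@H](C(=O)N(C)OC)[C@H]2[C@@H]1[C@@H]1C/C(C)=C\CC[C@](C)(O[Si](C)(C)C(C)(C)C)[C@H]2O1 | intermediate
27 | tricyclic C11 ketone with C14 Weinreb amide and C3–OTBS | O=C1CC[C@@H](C(=O)N(C)OC)[C@H]2[C@@H]1[C@@H]1C/C(C)=C\CC[C@](C)(O[Si](C)(C)C(C)(C)C)[C@H]2O1 | intermediate
28 | tricyclic (11R)-tertiary alcohol with C15 methyl ketone | O[C@]1(C)CC[C@@H](C(C)=O)[C@H]2[C@@H]1[C@@H]1C/C(C)=C\CC[C@](C)(O[Si](C)(C)C(C)(C)C)[C@H]2O1 | intermediate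
29 | C15 enol triflate | O[C@]1(C)CC[C@@H](C(=C)OS(=O)(=O)C(F)(F)F)[C@H]2[C@@H]1[C@@H]1C/C(C)=C\CC[C@](C)(O[Si](C)(C)C(C)(C)C)[C@H]2O1 | intermediate
30 | α-substituted acrylic acid (C15=CH2; C16OOH) | O[C@]1(C)CC[C@@H](C(=C)C(=O)O)[C@H]2[C@@H]1[C@@H]1C/C(C)=C\CC[C@](C)(O[Si](C)(C)C(C)(C)C)[C@H]2O1 | intermediate
31 | (15R)-propanoic acid with C3–OTBS | O[C@]1(C)CC[C@@H]([C@@H](C)C(=O)O)[C@H]2[C@@H]1[C@@H]1C/C(C)=C\CC[C@](C)(O[Si](C)(C)C(C)(C)C)[C@H]2O1 | intermediate
32 | seco-acid with free C3 and C11 alcohols | O[C@]1(C)CC[C@@H]([C@@H](C)C(=O)O)[C@H]2[C@@H]1[C@@H]1C/C(C)=C\CC[C@](C)(O)[C@H]2O1 | intermediate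
33 | mixed 2,4,6-trichlorobenzoic anhydride of 32 | O[C@]1(C)CC[C@@H]([C@@H](C)C(=O)OC(=O)c3c(Cl)cc(Cl)cc3Cl)[C@H]2[C@@H]1[C@@H]1C/C(C)=C\CC[C@](C)(O)[C@H]2O1 | intermediate
34 | 11-hydroxy lactone (deacetyl target) | O[C@]1(C)CC[C@@H]2[C@H]3[C@@H]1[C@@H]1C/C(C)=C\CC[C@](C)(OC(=O)[C@@H]2C)[C@H]3O1 | intermediate
35 | CNP0332402.2: (1S,2S,3S,6Z,9S,10R,11R,14R,15R)-11-acetoxy-2,9-epoxyeunicell-6-en-16,3-olide | CC(=O)O[C@]1(C)CC[C@@H]2[C@H]3[C@@H]1[C@@H]1C/C(C)=C\CC[C@](C)(OC(=O)[C@@H]2C)[C@H]3O1 | target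

**Totals and weak points**

Total step count: 26. Longest linear sequence: 26 steps (from 1; compounds 4, 6 and 9 are bought).

The three steps most likely to fail:

- Step 19 (silyloxydiene formation and cycloaddition). Vinyl ketone 24 carries a β-ether and may eliminate or polymerise on enolisation. The fallback leaves silicon out and sets out from 24: pyrrolidine (30 mol %) and AcOH in CHCl3 condense with the ketone to the cross-conjugated 2-(pyrrolidin-1-yl)diene F1 (dienamine activation). This cyclises in the same intramolecular Diels–Alder sense to the enamine cycloadduct F2, and aqueous work-up hydrolyses it to ketone 27, where the route is rejoined.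

- Step 23 (catalyst-controlled hydrogenation at C15). The chiral substrate may be mismatched with the catalyst. The fallback sets C15 by ring control and sets out from acrylic acid 30: HF·pyridine frees the C3 alcohol to give the dihydroxy acrylic acid F3, and Yamaguchi lactonisation gives the α-methylene ε-lactone F4. Hydrogenation of its exocyclic alkene with RhCl(PPh3)3 and H2 (inert to the trisubstituted C6=C7 alkene) should deliver hydrogen to the more open face of the lactone ring, that of H-14, and gives hydroxy lactone 34 directly. This facial preference is argued from a chair model of the lactone and is not established.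

- Step 25 (acylation of a tertiary alcohol to close a seven-membered lactone). The fallback changes the oxidation level and sets out from silyl-protected acid 31: LiAlH4 reduces the acid to the primary alcohol F5 and HF·pyridine gives the triol F6. TEMPO with PhI(OAc)2 then oxidises the primary alcohol to the aldehyde, which the C3 hydroxyl traps as the seven-membered lactol F7; this is oxidised on to lactone 34.

**Further compounds**
F1 | step 19 | (Z)-2-(pyrrolidin-1-yl)-1,3-diene on C9 with (E)-enamide on C2 | C=C/C(N1CCCC1)=C/[C@@H]1C/C(C)=C\CC[C@](C)(O[Si](C)(C)C(C)(C)C)[C@H](/C=C/C(=O)N(C)OC)O1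
F2 | step 19 | tricyclic enamine cycloadduct (C11 pyrrolidinyl enamine; C14 Weinreb amide) | C1(N3CCCC3)=CC[C@@H](C(=O)N(C)OC)[C@H]2[C@@H]1[C@@H]1C/C(C)=C\CC[C@](C)(O[Si](C)(C)C(C)(C)C)[C@H]2O1
F3 | step 23 | acrylic acid with free C3 and C11 alcohols | O[C@]1(C)CC[C@@H](C(=C)C(=O)O)[C@H]2[C@@H]1[C@@H]1C/C(C)=C\CC[C@](C)(O)[C@H]2O1
F4 | step 23 | α-methylene ε-lactone (C15=CH2) with free C11 alcohol | O[C@]1(C)CC[C@@H]2[C@H]3[C@@H]1[C@@H]1C/C(C)=C\CC[C@](C)(OC(=O)C2=C)[C@H]3O1
F5 | step 25 | (15R)-C16 primary alcohol with C3–OTBS | O[C@]1(C)CC[C@@H]([C@@H](C)CO)[C@H]2[C@@H]1[C@@H]1C/C(C)=C\CC[C@](C)(O[Si](C)(C)C(C)(C)C)[C@H]2O1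
F6 | step 25 | triol (C16, C3 and C11 hydroxyls) | O[C@]1(C)CC[C@@H]([C@@H](C)CO)[C@H]2[C@@H]1[C@@H]1C/C(C)=C\CC[C@](C)(O)[C@H]2O1
F7 | step 25 | seven-membered lactol (C16 hemiacetal to C3–O) | O[C@]1(C)CC[C@@H]2[C@H]3[C@@H]1[C@@H]1C/C(C)=C\CC[C@](C)(OC(O)[C@@H]2C)[C@H]3O1
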